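**Retrosynthetic overview**

1. Numbering: C1 is the acetoxy carbon; ring A is the cyclopentenone C1–C2=C3(Me)–C4(=O)–C5; C6 is the exocyclic CH; ring B is the tetrahydrofuran C7(Me)–C8–C9–C10–O; C11 is CMe2; C12, C13, C14 (CHMe) and C15 (ketone) complete the twelve-membered ring C.
2. The strategy rests on the ring A enone C2=C3(Me)–C4=O (H on C2, methyl on C3) beside the exocyclic C5=C6 alkene. This is what a C4 aldehyde C–H bond gives on adding across a C2≡C3 propynyl group on C1, so ring A is disconnected at C3–C4 (rhodium alkynal hydroacylation) with the E alkylidene already in place.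
3. Ring C is formed last, at C12–C13, by decarboxylative radical 12-endo cyclisation of a C12 radical onto a C15 methacryloyl ketone. That ketone is put on C1 before ring A exists, because no isopropenyl-metal could be used beside the cross-conjugated dienone.
4. The E-enal precursor goes back to a C4–C5≡C6 propargylic alcohol: hydroxyl-directed trans-hydrostannation fixes C5=C6, the derived alkenyllithium is acylated with dimethyl oxalate (C5–C1), and C1 is set by asymmetric addition of propyne.
5. Ring B is made first, as the 2,5-trans tetrahydrofuran, by cobalt-catalysed aerobic cyclisation of the (S)-alkenol from α,α-dimethyl-γ-butyrolactone and 4-bromo-2-methylbut-1-ene. Ring order: B, then A (key step), then C.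

Key step: step 19

Remark: THF* stands for the (2S,5S)-5-{4-[(tert-butyldiphenylsilyl)oxy]-2-methylbutan-2-yl}-2-methyltetrahydrofuran-2-yl group (ring B with the C11–C12 arm; the C6 arm on C7 and the C11 arm on C10 are trans, as in the target).
Assumption: the facial sense of the zinc/amino alcohol alkynylation of step 13 on this alkenyl ketoester is not predictable with certainty; the ligand antipode that gives (S)-C1 is used.
Assumption: the (14R) epimer is taken to be favoured in ring C both kinetically (hydrogen delivery from the outer face) and thermodynamically; C14 is the only enolisable centre of the target.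

**Route**

Step 1
Reactants: 1 α,α-dimethyl-γ-butyrolactone
Product: 2 4-hydroxy-N-methoxy-N,2,2-trimethylbutanamide
Conditions: MeNH(OMe)·HCl, AlMe3, CH2Cl2, 0 °C → rt; aq. potassium sodium tartrate (KNaC4H4O6); crude used at once
Reagents that add atoms: N,O-dimethylhydroxylamine hydrochloride, CNOC.Cl
Why: Weinreb aminolysis of a lactone by the aluminium amide opens the ring to the hydroxy Weinreb amide, which is silylated directly before it can relactonise.

Step 2
Reactants: 2 4-hydroxy-N-methoxy-N,2,2-trimethylbutanamide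
Product: 3 4-[(tert-butyldiphenylsilyl)oxy]-N-methoxy-N,2,2-trimethylbutanamide
Conditions: TBDPSCl, imidazole, DMF, rt
Reagents that add atoms: tert-butyl(chloro)diphenylsilane, CC(C)(C)[Si](Cl)(c1ccccc1)c1ccccc1
Why: Imidazole-promoted silylation of the primary alcohol gives an ether that survives organometallic, hydride and oxidative steps up to step 22.

Step 3
Reactants: 3 4-[(tert-butyldiphenylsilyl)oxy]-N-methoxy-N,2,2-trimethylbutanamide; 4 4-bromo-2-methylbut-1-ene
Product: 6 8-[(tert-butyldiphenylsilyl)oxy]-2,6,6-trimethyloct-1-en-5-one, via homoallyl Grignard reagent 5 (not isolated)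
Conditions: 4, Mg, THF, rt; then 3, THF, 0 °C → rt; aq. work-up
Reagents that add atoms: none
Why: Grignard addition to a Weinreb amide stops at the chelated tetrahedral adduct and gives the C10 ketone only on work-up, joining C9 to C10.

Step 4
Reactants: 6 8-[(tert-butyldiphenylsilyl)oxy]-2,6,6-trimethyloct-1-en-5-one
Product: 7 (5S)-8-[(tert-butyldiphenylsilyl)oxy]-2,6,6-trimethyloct-1-en-5-ol
Conditions: (R)-Me-CBS oxazaborolidine (0.3 equiv), catecholborane, toluene, −78 → −20 °C
Reagents that add atoms: none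
Why: Corey–Bakshi–Shibata reduction in which the tert-alkyl group (C11) is the large substituent, so the (R)-catalyst should give the (S)-carbinol at C10; catecholborane does not hydroborate the 1,1-disubstituted alkene.

Step 5
Reactants: 7 (5S)-8-[(tert-butyldiphenylsilyl)oxy]-2,6,6-trimethyloct-1-en-5-ol
Product: 8 (THF*)methanol
Conditions: Co(nmp)2 [nmp = 1-morpholinocarbamoyl-4,4-dimethylpentane-1,3-dionate] (10 mol%), O2 (1 atm), tBuOOH (10 mol%), iPrOH, 55 °C
Reagents that add atoms: dioxygen, O=O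
Why: Mukaiyama aerobic oxidative cyclisation of a pent-4-en-1-ol with divalent cobalt closes ring B 5-exo and places the new hydroxymethyl carbon (C6) trans to the C10 substituent, which sets the quaternary C7 as (S) relative to C10; any C7 epimer would be removed by chromatography here.

Step 6
Reactants: 8 (THF*)methanol
Product: 9 THF*-carbaldehyde
Conditions: Dess–Martin periodinane, NaHCO3, CH2Cl2, 0 °C → rt
Reagents that add atoms: none
Why: Dess–Martin oxidation of the primary alcohol gives an aldehyde whose α-carbon (C7) is quaternary and cannot epimerise.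

Step 7
Reactants: 9 THF*-carbaldehyde
Product: 10 THF*-ethyne (terminal alkyne C6≡C5)
Conditions: dimethyl (1-diazo-2-oxopropyl)phosphonate, K2CO3, MeOH, rt
Reagents that add atoms: dimethyl (1-diazo-2-oxopropyl)phosphonate, COP(=O)(OC)C(=[N+]=[N-])C(C)=O
Why: Seyferth–Gilbert homologation in the Ohira–Bestmann version converts the non-enolisable aldehyde into the terminal alkyne under mild base.

Step 8
Reactants: 10 THF*-ethyne
Product: 12 3-(THF*)prop-2-yn-1-ol, via lithium acetylide 11 (not isolated)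
Conditions: nBuLi, THF, −78 °C; (CH2O)n, −78 °C → rt
Reagents that add atoms: formaldehyde (as paraformaldehyde), C=O
Why: Acetylide addition to formaldehyde installs C4 as the propargylic alcohol that directs the next step.

Step 9
Reactants: 12 3-(THF*)prop-2-yn-1-ol
Product: 13 (2Z)-3-(THF*)-2-(tributylstannyl)prop-2-en-1-ol
Conditions: [Cp*RuCl]4 (2.5 mol%), Bu3SnH, CH2Cl2, rt
Reagents that add atoms: tributyltin hydride, CCCC[SnH](CCCC)CCCC
Why: Hydroxyl-directed ruthenium-catalysed trans-hydrostannation, in which the chloride ligand hydrogen-bonds to the C4 hydroxyl and steers tin to the proximal carbon C5 while H adds to C6 on the opposite side, so C4 and C7 end up trans across C5=C6 as the target requires.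

Step 10
Reactants: 13 (2Z)-3-(THF*)-2-(tributylstannyl)prop-2-en-1-ol
Product: 14 4-methoxybenzyl ether of 13
Conditions: NaH, PMBCl, Bu4NI (cat.), DMF, 0 °C → rt
Reagents that add atoms: 4-methoxybenzyl chloride, COc1ccc(CCl)cc1
Why: Williamson etherification at the stannane stage (no base-labile vinyl halide yet) gives a C4 ether that tolerates organolithium chemistry and is later removed oxidatively without touching silyl ethers.

Step 11
Reactants: 14 4-methoxybenzyl ether of 13
Product: 15 1-({[(2Z)-2-iodo-3-(THF*)prop-2-en-1-yl]oxy}methyl)-4-methoxybenzene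
Conditions: I2, CH2Cl2, 0 °C
Reagents that add atoms: iodine, II
Why: Iododestannylation replaces tin by iodine with retention of the alkene geometry.

Step 12
Reactants: 15 (Z)-alkenyl iodide; 16 dimethyl oxalate
Product: 18 methyl (3Z)-3-{[(4-methoxybenzyl)oxy]methyl}-2-oxo-4-(THF*)but-3-enoate, via alkenyllithium 17 (not isolated)
Conditions: tBuLi (2.1 equiv), Et2O, −78 °C; cannulated into 16 (3 equiv), THF, −78 °C; aq. work-up
Reagents that add atoms: none
Why: Iodine–lithium exchange proceeds with retention of geometry and the alkenyllithium is mono-acylated by excess dimethyl oxalate (inverse addition, tetrahedral adduct stable at −78 °C), forming C5–C1 and bringing in C1 and C15.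

Step 13
Reactants: 18 α-ketoester; 19 propyne
Product: 20 methyl (2S,3Z)-2-hydroxy-3-{[(4-methoxybenzyl)oxy]methyl}-2-(prop-1-yn-1-yl)-4-(THF*)but-3-enoate
Conditions: 19 (excess), Zn(OTf)2 (0.5 equiv), threo-2-(dimethylamino)-1-(4-nitrophenyl)-3-[(tert-butyldimethylsilyl)oxy]propan-1-ol (0.55 equiv, enantiomer as required for 20), Et3N (0.6 equiv), toluene, sealed tube, 60 °C
Reagents that add atoms: none
Why: Zinc triflate/chiral amino alcohol alkynylation of an α-ketoester, in which the zinc acetylide adds only to the more electrophilic C1 ketone and the ligand decides the face attacked, chosen to give (S)-C1.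

Step 14
Reactants: 20 tertiary propargylic alcohol
Product: 21 methyl (2S,3Z)-3-{[(4-methoxybenzyl)oxy]methyl}-2-(prop-1-yn-1-yl)-4-(THF*)-2-[(triethylsilyl)oxy]but-3-enoate
Conditions: Et3SiOTf, 2,6-lutidine, CH2Cl2, −78 → 0 °C
Reagents that add atoms: triethylsilyl trifluoromethanesulfonate, CC[Si](CC)(CC)OS(=O)(=O)C(F)(F)F
Why: Silyl triflate silylation caps the hindered tertiary C1 hydroxyl as an ether that cannot migrate under rhodium the way an ester could.

Step 15
Reactants: 21 silyl ether methyl ester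
Product: 22 (2S,3Z)-3-{[(4-methoxybenzyl)oxy]methyl}-2-(prop-1-yn-1-yl)-4-(THF*)-2-[(triethylsilyl)oxy]but-3-enal
Conditions: iBu2AlH (1.2 equiv), CH2Cl2, −78 °C; aq. potassium sodium tartrate (KNaC4H4O6)
Reagents that add atoms: none
Why: Partial reduction of an α-silyloxy ester with diisobutylaluminium hydride stops at the aluminium hemiacetal at −78 °C and gives the non-enolisable C15 aldehyde on work-up.

Step 16
Reactants: 22 C15 aldehyde; 23 isopropenylmagnesium bromide
Product: 24 (4S,5Z)-5-{[(4-methoxybenzyl)oxy]methyl}-2-methyl-4-(prop-1-yn-1-yl)-6-(THF*)-4-[(triethylsilyl)oxy]hexa-1,5-dien-3-ol (both C15 epimers)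
Conditions: 23, THF, −78 °C; aq. work-up at −78 °C
Reagents that add atoms: none
Why: Grignard addition to the aldehyde brings in C14, its methyl and C13; the new C15 carbinol centre is not controlled and is removed by oxidation in step 18, and the cold quench avoids silyl migration from the C1 oxygen.

Step 17
Reactants: 24 C15 allylic alcohol
Product: 25 (4S,5Z)-5-(hydroxymethyl)-2-methyl-4-(prop-1-yn-1-yl)-6-(THF*)-4-[(triethylsilyl)oxy]hexa-1,5-dien-3-ol (both C15 epimers)
Conditions: DDQ, CH2Cl2/pH 7 buffer, 0 °C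
Reagents that add atoms: none
Why: Oxidative cleavage of the 4-methoxybenzyl ether with DDQ frees the C4 hydroxyl and leaves both silyl ethers, the alkyne and the alkenes untouched.

Step 18
Reactants: 25 diol
Product: 26 (2E,3S)-5-methyl-4-oxo-3-(prop-1-yn-1-yl)-2-[(THF*)methylidene]-3-[(triethylsilyl)oxy]hex-5-enal (E-enal 4-alkynal: C4 aldehyde on C5, C5=C6 E, C1 carrying OSiEt3, propynyl and the C15 methacryloyl ketone)
Conditions: Dess–Martin periodinane (3 equiv), NaHCO3, CH2Cl2, 0 °C → rt
Reagents that add atoms: none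
Why: Dess–Martin oxidation converts both allylic alcohols in one operation, C4 to the enal and C15 to the methacryloyl ketone, under buffered conditions that do not isomerise C5=C6.

Step 19
Reactants: 26 E-enal 4-alkynal
Product: 27 (4S,5E)-2-methyl-4-(2-methylacryloyl)-5-[(THF*)methylidene]-4-[(triethylsilyl)oxy]cyclopent-2-en-1-one
Conditions: [Rh(dppe)]2(BF4)2 (10 mol%), acetone (degassed), rt → 40 °C
Reagents that add atoms: none
Why: Cationic univalent rhodium inserts into the C4–H bond of the enal to give an acyl rhodium hydride, which adds hydride and metal trans across the C2≡C3 propynyl group to a six-membered rhodacycle (Rh, C4, C5, C1, C2, C3), and C–C reductive elimination forms C3–C4. This is the known rhodium-catalysed cyclisation of 4-alkynals to cyclopent-2-enones, which accepts a fully substituted, oxygen-bearing carbon next to the alkyne (here C1); the conjugated, α-alkylidene aldehyde is a variation of the substrate that has not been examined. Ring A closes in a formal 5-endo-dig mode at C3–C4, which fixes the regiochemistry (acyl to the methyl-bearing carbon C3, hydrogen on C2); no stereocentre is created. The step needs chemoselectivity for the alkyne over the C13=C14 alkene of the methacryloyl ketone and retention of the E geometry at C5=C6: the quaternary C1 and the sp2 C5 hold formyl and alkyne within reach, the C13=C14 alkene could only react through a seven-membered rhodacycle, and hydrometalation of C5=C6 is disfavoured at the neopentyl-like C6. The C1 oxygen stays a silyl ether because an ester there would make the substrate a 3-acyloxy-1,4-enyne open to metal-induced acyloxy migration.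

Step 20
Reactants: 27 silyloxy dienone
Product: 28 (4S,5E)-4-hydroxy-2-methyl-4-(2-methylacryloyl)-5-[(THF*)methylidene]cyclopent-2-en-1-one
Conditions: HF·pyridine, pyridine, THF, 0 °C
Reagents that add atoms: none
Why: Buffered fluoride desilylation removes the triethylsilyl ether much faster than the primary tert-butyldiphenylsilyl ether, and the acidic medium avoids base-induced reactions of the dienone.

Step 21
Reactants: 28 tertiary alcohol
Product: 29 (1S,5E)-3-methyl-1-(2-methylacryloyl)-4-oxo-5-[(THF*)methylidene]cyclopent-2-en-1-yl acetate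
Conditions: Ac2O, DMAP, Et3N, CH2Cl2, rt
Reagents that add atoms: acetic anhydride, CC(=O)OC(C)=O
Why: DMAP-catalysed acylation installs the C1 acetate on the tertiary alcohol with retention, since the C1–O bond is not broken.

Step 22
Reactants: 29 tertiary acetate
Product: 30 (1S,5E)-5-{[(2S,5S)-5-(4-hydroxy-2-methylbutan-2-yl)-2-methyltetrahydrofuran-2-yl]methylidene}-3-methyl-1-(2-methylacryloyl)-4-oxocyclopent-2-en-1-yl acetate
Conditions: HF·pyridine, THF, rt
Reagents that add atoms: none
Why: Fluoride desilylation under acidic conditions removes the tert-butyldiphenylsilyl ether without acetate migration or cleavage.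

Step 23
Reactants: 30 primary alcohol
Product: 31 3-[(2S,5S)-5-{(E)-[(2S)-2-acetoxy-4-methyl-2-(2-methylacryloyl)-5-oxocyclopent-3-en-1-ylidene]methyl}-5-methyltetrahydrofuran-2-yl]-3-methylbutanoic acid
Conditions: TEMPO (20 mol%), PhI(OAc)2, MeCN/H2O, rt
Reagents that add atoms: water, O
Why: TEMPO/hypervalent iodine oxidation takes the primary alcohol through the aldehyde hydrate to the acid and leaves enones and the acetate intact.

Step 24
Reactants: 31 carboxylic acid
Product: 32 1,3-dioxoisoindolin-2-yl ester of 31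
Conditions: N-hydroxyphthalimide, DIC, DMAP (cat.), CH2Cl2, rt
Reagents that add atoms: N-hydroxyphthalimide, O=C1c2ccccc2C(=O)N1O
Why: Carbodiimide (Steglich-type) esterification gives the redox-active ester needed for reductive decarboxylation.

Step 25
Reactants: 32 redox-active ester
Product: 33 CNP0144863.1 (1S,5E,7S,10S,14R in the overview numbering)
Conditions: Ru(bpy)3(PF6)2 (2 mol%), Hantzsch ester (diethyl 2,6-dimethyl-1,4-dihydropyridine-3,5-dicarboxylate), iPr2NEt, CH2Cl2 (1 mM, slow addition of 32), blue LEDs, rt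
Reagents that add atoms: none
Why: Single-electron reduction of the N-acyloxyphthalimide releases CO2 and the primary C12 radical, which closes ring C by 12-endo-trig Giese addition to C13 of the methacryloyl ketone (decarboxylative radical macrocyclisation); a six-membered closure onto C6 is excluded by the trans arrangement on ring B, and the C14 α-keto radical is reduced and protonated from the outer face of the ring, which should give (14R), with equilibration at this sole enolisable centre as a corrective.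

**Compound list**

1 | α,α-dimethyl-γ-butyrolactone | CC1(C)CCOC1=O | starting material
2 | 4-hydroxy-N-methoxy-N,2,2-trimethylbutanamide | CON(C)C(=O)C(C)(C)CCO | intermediate
3 | 4-[(tert-butyldiphenylsilyl)oxy]-N-methoxy-N,2,2-trimethylbutanamide | CON(C)C(=O)C(C)(C)CCO[Si](c1ccccc1)(c1ccccc1)C(C)(C)C | intermediate
4 | 4-bromo-2-methylbut-1-ene | C=C(C)CCBr | starting material
5 | (3-methylbut-3-en-1-yl)magnesium bromide | C=C(C)CC[Mg]Br | intermediate
6 | 8-[(tert-butyldiphenylsilyl)oxy]-2,6,6-trimethyloct-1-en-5-one | C=C(C)CCC(=O)C(C)(C)CCO[Si](c1ccccc1)(c1ccccc1)C(C)(C)C | intermediate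
7 | (5S)-8-[(tert-butyldiphenylsilyl)oxy]-2,6,6-trimethyloct-1-en-5-ol | C=C(C)CC[C@H](O)C(C)(C)CCO[Si](c1ccccc1)(c1ccccc1)C(C)(C)C | intermediate
8 | (THF*)methanol | OC[C@]1(C)CC[C@H](O1)C(C)(C)CCO[Si](c1ccccc1)(c1ccccc1)C(C)(C)C | intermediate
9 | THF*-carbaldehyde | O=C[C@]1(C)CC[C@H](O1)C(C)(C)CCO[Si](c1ccccc1)(c1ccccc1)C(C)(C)C | intermediate
10 | THF*-ethyne | C#C[C@]1(C)CC[C@H](O1)C(C)(C)CCO[Si](c1ccccc1)(c1ccccc1)C(C)(C)C | intermediate
11 | lithium acetylide of 10 | [Li]C#C[C@]1(C)CC[C@H](O1)C(C)(C)CCO[Si](c1ccccc1)(c1ccccc1)C(C)(C)C | intermediate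
12 | 3-(THF*)prop-2-yn-1-ol | OCC#C[C@]1(C)CC[C@H](O1)C(C)(C)CCO[Si](c1ccccc1)(c1ccccc1)C(C)(C)C | intermediate
13 | (2Z)-3-(THF*)-2-(tributylstannyl)prop-2-en-1-ol | OC/C(=C/[C@]1(C)CC[C@H](O1)C(C)(C)CCO[Si](c1ccccc1)(c1ccccc1)C(C)(C)C)[Sn](CCCC)(CCCC)CCCC | intermediate
14 | 4-methoxybenzyl ether of 13 | COc1ccc(COC/C(=C/[C@]2(C)CC[C@H](O2)C(C)(C)CCO[Si](c3ccccc3)(c3ccccc3)C(C)(C)C)[Sn](CCCC)(CCCC)CCCC)cc1 | intermediate
15 | 1-({[(2Z)-2-iodo-3-(THF*)prop-2-en-1-yl]oxy}methyl)-4-methoxybenzene | COc1ccc(COC/C(I)=C/[C@]2(C)CC[C@H](O2)C(C)(C)CCO[Si](c3ccccc3)(c3ccccc3)C(C)(C)C)cc1 | intermediate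
16 | dimethyl oxalate | COC(=O)C(=O)OC | starting material
17 | alkenyllithium from 15 (Li in place of I) | COc1ccc(COC/C([Li])=C/[C@]2(C)CC[C@H](O2)C(C)(C)CCO[Si](c3ccccc3)(c3ccccc3)C(C)(C)C)cc1 | intermediate
18 | methyl (3Z)-3-{[(4-methoxybenzyl)oxy]methyl}-2-oxo-4-(THF*)but-3-enoate | COc1ccc(COC/C(=C/[C@]2(C)CC[C@H](O2)C(C)(C)CCO[Si](c3ccccc3)(c3ccccc3)C(C)(C)C)C(=O)C(=O)OC)cc1 | intermediate
19 | propyne | CC#C | starting material
20 | methyl (2S,3Z)-2-hydroxy-3-{[(4-methoxybenzyl)oxy]methyl}-2-(prop-1-yn-1-yl)-4-(THF*)but-3-enoate | COc1ccc(COC/C(=C/[C@]2(C)CC[C@H](O2)C(C)(C)CCO[Si](c3ccccc3)(c3ccccc3)C(C)(C)C)[C@@](O)(C#CC)C(=O)OC)cc1 | intermediate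
21 | methyl (2S,3Z)-3-{[(4-methoxybenzyl)oxy]methyl}-2-(prop-1-yn-1-yl)-4-(THF*)-2-[(triethylsilyl)oxy]but-3-enoate | COc1ccc(COC/C(=C/[C@]2(C)CC[C@H](O2)C(C)(C)CCO[Si](c3ccccc3)(c3ccccc3)C(C)(C)C)[C@@](O[Si](CC)(CC)CC)(C#CC)C(=O)OC)cc1 | intermediate
22 | (2S,3Z)-3-{[(4-methoxybenzyl)oxy]methyl}-2-(prop-1-yn-1-yl)-4-(THF*)-2-[(triethylsilyl)oxy]but-3-enal | COc1ccc(COC/C(=C/[C@]2(C)CC[C@H](O2)C(C)(C)CCO[Si](c3ccccc3)(c3ccccc3)C(C)(C)C)[C@@](O[Si](CC)(CC)CC)(C#CC)C=O)cc1 | intermediate
23 | isopropenylmagnesium bromide | C=C(C)[Mg]Br | starting material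
24 | (4S,5Z)-5-{[(4-methoxybenzyl)oxy]methyl}-2-methyl-4-(prop-1-yn-1-yl)-6-(THF*)-4-[(triethylsilyl)oxy]hexa-1,5-dien-3-ol, both C15 epimers | COc1ccc(COC/C(=C/[C@]2(C)CC[C@H](O2)C(C)(C)CCO[Si](c3ccccc3)(c3ccccc3)C(C)(C)C)[C@@](O[Si](CC)(CC)CC)(C#CC)C(O)C(C)=C)cc1 | intermediate
25 | (4S,5Z)-5-(hydroxymethyl)-2-methyl-4-(prop-1-yn-1-yl)-6-(THF*)-4-[(triethylsilyl)oxy]hexa-1,5-dien-3-ol, both C15 epimers | OC/C(=C/[C@]1(C)CC[C@H](O1)C(C)(C)CCO[Si](c1ccccc1)(c1ccccc1)C(C)(C)C)[C@@](O[Si](CC)(CC)CC)(C#CC)C(O)C(C)=C | intermediate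
26 | (2E,3S)-5-methyl-4-oxo-3-(prop-1-yn-1-yl)-2-[(THF*)methylidene]-3-[(triethylsilyl)oxy]hex-5-enal | O=C/C(=C/[C@]1(C)CC[C@H](O1)C(C)(C)CCO[Si](c1ccccc1)(c1ccccc1)C(C)(C)C)[C@@](O[Si](CC)(CC)CC)(C#CC)C(=O)C(C)=C | intermediate
27 | (4S,5E)-2-methyl-4-(2-methylacryloyl)-5-[(THF*)methylidene]-4-[(triethylsilyl)oxy]cyclopent-2-en-1-one | C=C(C)C(=O)[C@]1(O[Si](CC)(CC)CC)C=C(C)C(=O)/C1=C/[C@]1(C)CC[C@H](O1)C(C)(C)CCO[Si](c1ccccc1)(c1ccccc1)C(C)(C)C | intermediate
28 | (4S,5E)-4-hydroxy-2-methyl-4-(2-methylacryloyl)-5-[(THF*)methylidene]cyclopent-2-en-1-one | C=C(C)C(=O)[C@]1(O)C=C(C)C(=O)/C1=C/[C@]1(C)CC[C@H](O1)C(C)(C)CCO[Si](c1ccccc1)(c1ccccc1)C(C)(C)C | intermediate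
29 | (1S,5E)-3-methyl-1-(2-methylacryloyl)-4-oxo-5-[(THF*)methylidene]cyclopent-2-en-1-yl acetate | C=C(C)C(=O)[C@]1(OC(C)=O)C=C(C)C(=O)/C1=C/[C@]1(C)CC[C@H](O1)C(C)(C)CCO[Si](c1ccccc1)(c1ccccc1)C(C)(C)C | intermediate
30 | (1S,5E)-5-{[(2S,5S)-5-(4-hydroxy-2-methylbutan-2-yl)-2-methyltetrahydrofuran-2-yl]methylidene}-3-methyl-1-(2-methylacryloyl)-4-oxocyclopent-2-en-1-yl acetate | C=C(C)C(=O)[C@]1(OC(C)=O)C=C(C)C(=O)/C1=C/[C@]1(C)CC[C@H](O1)C(C)(C)CCO | intermediate
31 | 3-[(2S,5S)-5-{(E)-[(2S)-2-acetoxy-4-methyl-2-(2-methylacryloyl)-5-oxocyclopent-3-en-1-ylidene]methyl}-5-methyltetrahydrofuran-2-yl]-3-methylbutanoic acid | C=C(C)C(=O)[C@]1(OC(C)=O)C=C(C)C(=O)/C1=C/[C@]1(C)CC[C@H](O1)C(C)(C)CC(=O)O | intermediate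
32 | 1,3-dioxoisoindolin-2-yl ester of 31 | C=C(C)C(=O)[C@]1(OC(C)=O)C=C(C)C(=O)/C1=C/[C@]1(C)CC[C@H](O1)C(C)(C)CC(=O)ON1C(=O)c2ccccc2C1=O | intermediate
33 | CNP0144863.1: ring A 1-acetoxy-3-methylcyclopent-2-en-4-one fused at C1/C5 to the twelve-membered ring C, C5=C6 E, 7,10-epoxy bridge (ring B), 7-methyl, 11,11-dimethyl, 14-methyl, 15-oxo; 1S,7S,10S,14R | CC(=O)O[C@@]12C=C(C)C(=O)/C1=C/[C@]1(C)CC[C@H](O1)C(C)(C)CC[C@@H](C)C2=O | target

**Step count and risks**

Total steps: 25. Longest linear sequence: 25 steps (1 → 33).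

Steps most likely to fail:

1. Step 19 (ring A closure). After C–H insertion the conjugated acyl rhodium hydride may lose carbon monoxide, or return hydride to C5=C6 and scramble its geometry, faster than it adds across the alkyne. The fallback closes the same C3–C4 bond without rhodium; it sets out from 21 and comes back at 27. Ruthenium-catalysed trans-hydrosilylation of the propynyl group of 21 (BnMe2SiH, [Cp*Ru(MeCN)3]PF6, CH2Cl2) should give the (Z)-vinylsilane F1 with silicon on C3, distal to the C1 oxygen and cis to C1. Iododesilylation (N-iodosuccinimide, (CF3)2CHOH, 0 °C) gives with retention the (Z)-alkenyl iodide F2. The operations of steps 15 to 18 then give in turn the C15 aldehyde F3, the C15 allylic alcohol F4, the diol F5 and the iodo enal F6. CrCl2 with catalytic NiCl2 in DMF adds the C3 alkenylchromium to the C4 aldehyde (Nozaki–Hiyama–Kishi cyclisation, selective for the aldehyde over both ketones) to give the ring A carbinol F7, and Dess–Martin oxidation of this doubly allylic alcohol gives 27.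

2. Step 25 (ring C closure). The C12 radical may be reduced or may add intermolecularly before the twelve-membered ring closes, and hydrogen delivery to C14 may show poor facial selectivity. The fallback replaces the reductive photoredox manifold by a group-transfer radical chain without a hydrogen donor; it sets out from 31 and comes back at 33. The acid 31 is converted (N-hydroxypyridine-2-thione, DCC, CH2Cl2, dark) into the thiohydroxamate (Barton) ester F8. Visible-light photolysis at high dilution lets the C12 radical cyclise onto C13 and the C14 radical take the 2-pyridylthio group from a further molecule of F8, giving the macrocyclic C14 sulfide F9. The C–S bond is then cleaved with Bu3SnH and Et3B/air in toluene at rt, a separately chosen hydrogen donor delivering H to C14, to give 33; the C14 ratio can still be corrected by base equilibration.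

3. Step 13 (C1 stereocentre). Addition to the hindered C1 ketone may be slow, and facial selectivity may be poor if substrate and ligand are mismatched. The fallback uses auxiliary control with a stoichiometric Grignard reagent; it sets out from 15 and comes back at 22. Methyl (1S,2R,5S)-8-phenylmenthyl oxalate F10 is made from (+)-8-phenylmenthol and methyl chlorooxoacetate (pyridine, CH2Cl2). The alkenyllithium 17 from 15 attacks its less hindered methyl ester carbonyl to give the 8-phenylmenthyl ketoester F11. 1-Propynylmagnesium bromide (THF, −78 °C) adds to the chelated, syn-coplanar dicarbonyl from the face not shielded by the phenyl ring to give the tertiary alcohol F12 (the auxiliary antipode is used if the sense of induction demands it). Et3SiOTf/2,6-lutidine gives the silyl ether F13, excess iBu2AlH reduces the hindered ester to the primary alcohol F14 with release of the auxiliary, and Dess–Martin oxidation gives 22.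

**Further compounds**

F1 | step 19 | (Z)-vinylsilane: 21 with the propynyl group replaced by (Z)-2-[benzyl(dimethyl)silyl]prop-1-en-1-yl | COc1ccc(COC/C(=C/[C@]2(C)CC[C@H](O2)C(C)(C)CCO[Si](c3ccccc3)(c3ccccc3)C(C)(C)C)[C@@](O[Si](CC)(CC)CC)(/C=C(/C)[Si](C)(C)Cc3ccccc3)C(=O)OC)cc1
F2 | step 19 | (Z)-alkenyl iodide: 21 with the propynyl group replaced by (Z)-2-iodoprop-1-en-1-yl | COc1ccc(COC/C(=C/[C@]2(C)CC[C@H](O2)C(C)(C)CCO[Si](c3ccccc3)(c3ccccc3)C(C)(C)C)[C@@](O[Si](CC)(CC)CC)(/C=C(/C)I)C(=O)OC)cc1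
F3 | step 19 | C15 aldehyde from F2 (iodo analogue of 22) | COc1ccc(COC/C(=C/[C@]2(C)CC[C@H](O2)C(C)(C)CCO[Si](c3ccccc3)(c3ccccc3)C(C)(C)C)[C@@](O[Si](CC)(CC)CC)(/C=C(/C)I)C=O)cc1
F4 | step 19 | C15 allylic alcohol from F3 (iodo analogue of 24, both C15 epimers) | COc1ccc(COC/C(=C/[C@]2(C)CC[C@H](O2)C(C)(C)CCO[Si](c3ccccc3)(c3ccccc3)C(C)(C)C)[C@@](O[Si](CC)(CC)CC)(/C=C(/C)I)C(O)C(C)=C)cc1
F5 | step 19 | diol from F4 (iodo analogue of 25, both C15 epimers) | OC/C(=C/[C@]1(C)CC[C@H](O1)C(C)(C)CCO[Si](c1ccccc1)(c1ccccc1)C(C)(C)C)[C@@](O[Si](CC)(CC)CC)(/C=C(/C)I)C(O)C(C)=C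
F6 | step 19 | iodo enal (iodo analogue of 26) | O=C/C(=C/[C@]1(C)CC[C@H](O1)C(C)(C)CCO[Si](c1ccccc1)(c1ccccc1)C(C)(C)C)[C@@](O[Si](CC)(CC)CC)(/C=C(/C)I)C(=O)C(C)=C
F7 | step 19 | ring A carbinol: 27 with C4 as CH(OH), both C4 epimers | C=C(C)C(=O)[C@]1(O[Si](CC)(CC)CC)C=C(C)C(O)/C1=C/[C@]1(C)CC[C@H](O1)C(C)(C)CCO[Si](c1ccccc1)(c1ccccc1)C(C)(C)C
F8 | step 25 | 2-thioxopyridin-1(2H)-yl ester of 31 | C=C(C)C(=O)[C@]1(OC(C)=O)C=C(C)C(=O)/C1=C/[C@]1(C)CC[C@H](O1)C(C)(C)CC(=O)On1ccccc1=S
F9 | step 25 | 14-(pyridin-2-ylsulfanyl) derivative of 33, both C14 epimers | CC(=O)O[C@@]12C=C(C)C(=O)/C1=C/[C@]1(C)CC[C@H](O1)C(C)(C)CCC(C)(Sc1ccccn1)C2=O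
F10 | step 13 | methyl (1S,2R,5S)-8-phenylmenthyl oxalate | COC(=O)C(=O)O[C@H]1C[C@@H](C)CC[C@@H]1C(C)(C)c1ccccc1
F11 | step 13 | (1S,2R,5S)-8-phenylmenthyl ester analogue of 18 | COc1ccc(COC/C(=C/[C@]2(C)CC[C@H](O2)C(C)(C)CCO[Si](c3ccccc3)(c3ccccc3)C(C)(C)C)C(=O)C(=O)O[C@H]3C[C@@H](C)CC[C@@H]3C(C)(C)c3ccccc3)cc1
F12 | step 13 | (1S,2R,5S)-8-phenylmenthyl ester analogue of 20 | COc1ccc(COC/C(=C/[C@]2(C)CC[C@H](O2)C(C)(C)CCO[Si](c3ccccc3)(c3ccccc3)C(C)(C)C)[C@@](O)(C#CC)C(=O)O[C@H]3C[C@@H](C)CC[C@@H]3C(C)(C)c3ccccc3)cc1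
F13 | step 13 | (1S,2R,5S)-8-phenylmenthyl ester analogue of 21 | COc1ccc(COC/C(=C/[C@]2(C)CC[C@H](O2)C(C)(C)CCO[Si](c3ccccc3)(c3ccccc3)C(C)(C)C)[C@@](O[Si](CC)(CC)CC)(C#CC)C(=O)O[C@H]3C[C@@H](C)CC[C@@H]3C(C)(C)c3ccccc3)cc1
F14 | step 13 | (2S,3Z)-3-{[(4-methoxybenzyl)oxy]methyl}-2-(prop-1-yn-1-yl)-4-(THF*)-2-[(triethylsilyl)oxy]but-3-en-1-ol | COc1ccc(COC/C(=C/[C@]2(C)CC[C@H](O2)C(C)(C)CCO[Si](c3ccccc3)(c3ccccc3)C(C)(C)C)[C@@](O[Si](CC)(CC)CC)(C#CC)CO)cc1
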